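**Plan**
- Retrosynthesis: the C3–O angelate and the primary acetate are cut first, then the C5 acetyl (back to C–Br). The resulting allylic diol is traced to a cis-fused α-methylene γ-lactone, whose C3–O bond is cut to a benzylic C–H of a 2-(dihydrobenzofuran-2-yl)acrylic acid. Last, O1–C2 and C3–C3a are cut to an iodoresorcinol and a 2-substituted butadiene.
- Forward: diene by Suzuki coupling, dihydrofuran ring by palladium heteroannulation, side chain oxidised to the acrylic acid, lactone ring closed onto C3–H, lactone opened by reduction, then acetyl, acetate and angelate installed.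
- Enabling feature: C3 is benzylic (O1 ortho and the C6 oxygen para to C3a) and lies γ to the side-chain carbon that ends as CH2OAc. A carboxyl on that carbon reaches the syn C3–H and can only form a cis-fused five-membered lactone on the dihydrofuran ring.
- Stereochemistry: C2 comes from the chiral ligand in the heteroannulation; C3 is relayed from C2 by the obligatory cis fusion of the lactone.

Key step: step 9

Remark: the target's descriptors are read as (2R,3R), which places the C2 side chain and the C3 angelate cis on the dihydrofuran ring.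

**Step 1**
Reactants: 1 4-bromoresorcinol (4-bromobenzene-1,3-diol)
Product: 2 4-bromo-6-iodobenzene-1,3-diol
Conditions: ICl (1.0 equiv), Et2O, 0 °C to rt
Reagents that add atoms: iodine monochloride, ClI
Why: Electrophilic aromatic iodination; C6, para to one hydroxyl and ortho to the other, is the most activated unhindered site, so substitution there should outrun attack at C2 between the two hydroxyls.

**Step 2**
Reactants: 3 2-bromoprop-2-en-1-ol
Product: 4 [(2-bromoprop-2-en-1-yl)oxy](tert-butyl)dimethylsilane
Conditions: TBSCl, imidazole, CH2Cl2, 0 °C to rt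
Reagents that add atoms: tert-butyldimethylsilyl chloride, CC(C)(C)[Si](C)(C)Cl
Why: Routine silylation of a primary alcohol; the silyl ether masks the oxygen through both palladium steps and makes the later diene less volatile.

**Step 3**
Reactants: 4 [(2-bromoprop-2-en-1-yl)oxy](tert-butyl)dimethylsilane; 5 vinylboronic acid pinacol ester
Product: 6 tert-butyldimethyl[(2-methylidenebut-3-en-1-yl)oxy]silane
Conditions: PdCl2(dppf) (3 mol %), K2CO3, THF/H2O, 60 °C
Reagents that add atoms: none
Why: Suzuki–Miyaura coupling of an alkenyl bromide with an alkenylboronate is a standard entry to 2-substituted buta-1,3-dienes, and the silyl ether is inert to aqueous carbonate at this temperature.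

**Step 4**
Reactants: 2 4-bromo-6-iodobenzene-1,3-diol; 6 tert-butyldimethyl[(2-methylidenebut-3-en-1-yl)oxy]silane (1.3 equiv)
Product: 7 (2S)-5-bromo-2-{3-[(tert-butyldimethylsilyl)oxy]prop-1-en-2-yl}-2,3-dihydro-1-benzofuran-6-ol
Conditions: Pd2(dba)3·CHCl3 (2.5 mol %), chiral tert-butanesulfinamide-derived monophosphine (TY-Phos type, 10 mol %), PhONa (2.2 equiv), toluene, 60 °C
Reagents that add atoms: none
Why: Enantioselective Heck/Tsuji–Trost heteroannulation of an ortho-halophenol with a 1,3-diene (asymmetric Larock-type annulation): zerovalent palladium inserts into C–I before C–Br, the aryl group adds to the terminal carbon of the unsubstituted vinyl unit, the phenoxide ortho to the new bond closes the five-membered ring on the internal terminus of the π-allyl complex, and the ligand, available as either antipode, is chosen to give the 2S centre.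

**Step 5**
Reactants: 7 (2S)-5-bromo-2-{3-[(tert-butyldimethylsilyl)oxy]prop-1-en-2-yl}-2,3-dihydro-1-benzofuran-6-ol
Product: 8 (2S)-5-bromo-2-{3-[(tert-butyldimethylsilyl)oxy]prop-1-en-2-yl}-2,3-dihydro-1-benzofuran-6-yl acetate
Conditions: Ac2O, pyridine, DMAP (5 mol %), CH2Cl2, 0 °C to rt
Reagents that add atoms: acetic anhydride, CC(=O)OC(C)=O
Why: DMAP-catalysed acylation of the only free hydroxyl; the acetate lowers the electron density of the ring ahead of the oxidative key step.

**Step 6**
Reactants: 8 (2S)-5-bromo-2-{3-[(tert-butyldimethylsilyl)oxy]prop-1-en-2-yl}-2,3-dihydro-1-benzofuran-6-yl acetate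
Product: 9 (2S)-5-bromo-2-(3-hydroxyprop-1-en-2-yl)-2,3-dihydro-1-benzofuran-6-yl acetate
Conditions: HF·pyridine, THF/pyridine, 0 °C to rt
Reagents that add atoms: none
Why: Fluoride cleavage of a primary silyl ether under weakly acidic buffered conditions, which should leave the aryl acetate and the allyl aryl ether untouched.

**Step 7**
Reactants: 9 (2S)-5-bromo-2-(3-hydroxyprop-1-en-2-yl)-2,3-dihydro-1-benzofuran-6-yl acetate
Product: 10 (2S)-5-bromo-2-(3-oxoprop-1-en-2-yl)-2,3-dihydro-1-benzofuran-6-yl acetate
Conditions: Dess–Martin periodinane, CH2Cl2, 0 °C to rt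
Reagents that add atoms: none
Why: Dess–Martin oxidation takes the primary allylic alcohol to the enal without amine or phosphine, so nothing can add to the new acceptor and expel the aryloxide from C2; the enal is used at once.

**Step 8**
Reactants: 10 (2S)-5-bromo-2-(3-oxoprop-1-en-2-yl)-2,3-dihydro-1-benzofuran-6-yl acetate
Product: 11 2-[(2S)-6-acetoxy-5-bromo-2,3-dihydro-1-benzofuran-2-yl]prop-2-enoic acid
Conditions: NaClO2, NaH2PO4, 2-methylbut-2-ene, t-BuOH/H2O, 0 °C to rt
Reagents that add atoms: sodium chlorite, [Na+].[O-]Cl=O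
Why: Pinnick oxidation converts enals to enoic acids without touching the alkene, and the alkene scavenger traps hypochlorous acid before it can chlorinate the arene.

**Step 9**
Reactants: 11 2-[(2S)-6-acetoxy-5-bromo-2,3-dihydro-1-benzofuran-2-yl]prop-2-enoic acid
Product: 13 (3aR,8bR)-6-acetoxy-7-bromo-3-methylidene-3a,8b-dihydro-2H-furo[3,2-b][1]benzofuran-2-one (cis-fused α-methylene γ-lactone), via acyl hypoiodite 12 (not isolated)
Conditions: PhI(OAc)2 (1.5 equiv), I2 (0.5 equiv), 1,2-dichloroethane (0.02 M, degassed), white LED, 0–10 °C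
Reagents that add atoms: none
Why: PhI(OAc)2 and I2 give acetyl hypoiodite, which turns the acid into acyl hypoiodite 12; light cleaves its O–I bond, and the acyloxy radical, sitting on an sp2 carbon and so slow to lose CO2, removes the C3 hydrogen syn to the side chain by 1,5-hydrogen transfer through a six-membered transition state. The benzylic radical, stabilised by O1 and the C6 oxygen, is trapped by iodine and ionises, and the carboxylate closes the γ-lactone in a 5-exo sense (exo-tet on the iodide, exo-trig on the cation). The closest known reactions are the benzylic C–H lactonisations of 2-alkylbenzoic and 4-arylbutanoic acids with PhI(OAc)2 and iodine or bromide. The new C3 centre is controlled by the C2 centre, because a bicyclo[3.3.0] lactone can only be cis-fused, so oxygen arrives on the face that carries the side chain. The step needs C3–H over C2–H selectivity and must avoid ring iodination and aromatisation to the benzofuran: the intramolecular transfer reaches only C3–H, bromine blocks the position para to O1, the acetate and bromine lower the ring's electron density, and dilution, low temperature and fast ring closure hold back proton loss from C2.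

**Step 10**
Reactants: 13 (3aR,8bR)-6-acetoxy-7-bromo-3-methylidene-3a,8b-dihydro-2H-furo[3,2-b][1]benzofuran-2-one
Product: 14 (2R,3R)-5-bromo-2-(3-hydroxyprop-1-en-2-yl)-2,3-dihydro-1-benzofuran-3,6-diol
Conditions: i-Bu2AlH (6 equiv), CH2Cl2, −78 to −20 °C; aq. KNaC4H4O6 (potassium sodium tartrate) work-up
Reagents that add atoms: none
Why: i-Bu2AlH reduces the α-methylene γ-lactone in 1,2-fashion through the lactol to the 2-methylene-1,4-diol and cleaves the aryl acetate in the same operation, leaving C–Br and both stereocentres untouched; the neutral tartrate work-up keeps the electron-rich benzylic alcohol away from acid.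

**Step 11**
Reactants: 14 (2R,3R)-5-bromo-2-(3-hydroxyprop-1-en-2-yl)-2,3-dihydro-1-benzofuran-3,6-diol
Product: 16 1-[(2R,3R)-3,6-dihydroxy-2-(3-hydroxyprop-1-en-2-yl)-2,3-dihydro-1-benzofuran-5-yl]ethan-1-one, via ethoxyvinyl arene 15 (not isolated)
Conditions: tributyl(1-ethoxyvinyl)stannane, Pd(P(t-Bu)3)2 (5 mol %), CsF (2.2 equiv), 1,4-dioxane, 50 °C; then 0.5 M aq. HCl, THF, 0 °C, short contact
Reagents that add atoms: tributyl(1-ethoxyvinyl)stannane, CCCC[Sn](CCCC)(CCCC)C(=C)OCC; water, O
Why: Fluoride-promoted Stille coupling with an acetyl-anion equivalent followed by enol ether hydrolysis; it is placed after the reduction (no conjugate acceptor left) and before any allylic ester exists, so zerovalent palladium has only the C–Br bond to attack, and cold dilute acid hydrolyses the enol ether far faster than it ionises the C3 alcohol.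

**Step 12**
Reactants: 16 1-[(2R,3R)-3,6-dihydroxy-2-(3-hydroxyprop-1-en-2-yl)-2,3-dihydro-1-benzofuran-5-yl]ethan-1-one
Product: 17 2-[(2R,3R)-5-acetyl-3,6-dihydroxy-2,3-dihydro-1-benzofuran-2-yl]prop-2-en-1-yl acetate
Conditions: AcCl (1.05 equiv), 2,4,6-collidine, CH2Cl2, −78 °C
Reagents that add atoms: acetyl chloride, CC(=O)Cl
Why: Low-temperature acetylation with AcCl and collidine is selective for primary over secondary hydroxyls; the phenol is tied up in a hydrogen bond to the ortho acetyl carbonyl and the C3 hydroxyl is secondary and flanked by the ring and the side chain.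

**Step 13**
Reactants: 17 2-[(2R,3R)-5-acetyl-3,6-dihydroxy-2,3-dihydro-1-benzofuran-2-yl]prop-2-en-1-yl acetate; 18 angelic acid ((2Z)-2-methylbut-2-enoic acid)
Product: 20 (2R,3R)-5-acetyl-2-[3-(acetyloxy)prop-1-en-2-yl]-6-hydroxy-2,3-dihydro-1-benzofuran-3-yl (2Z)-2-methylbut-2-enoate, via mixed anhydride 19 (not isolated)
Conditions: 18, 2,4,6-trichlorobenzoyl chloride, Et3N, toluene, rt; then 17, 75 °C
Reagents that add atoms: none
Why: Yamaguchi-type mixed-anhydride esterification run without a nucleophilic catalyst, a protocol used to transfer the angeloyl group without Z-to-E isomerisation; the chelated phenol is much the weaker nucleophile, and C3 keeps its configuration because only the O–H bond reacts.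

**Compound list**
1 | 4-bromoresorcinol (4-bromobenzene-1,3-diol) | Oc1ccc(Br)c(O)c1 | starting material
2 | 4-bromo-6-iodobenzene-1,3-diol | Oc1cc(O)c(Br)cc1I | intermediate
3 | 2-bromoprop-2-en-1-ol | C=C(Br)CO | starting material
4 | [(2-bromoprop-2-en-1-yl)oxy](tert-butyl)dimethylsilane | C=C(Br)CO[Si](C)(C)C(C)(C)C | intermediate
5 | vinylboronic acid pinacol ester | C=CB1OC(C)(C)C(C)(C)O1 | starting material
6 | tert-butyldimethyl[(2-methylidenebut-3-en-1-yl)oxy]silane | C=CC(=C)CO[Si](C)(C)C(C)(C)C | intermediate
7 | (2S)-5-bromo-2-{3-[(tert-butyldimethylsilyl)oxy]prop-1-en-2-yl}-2,3-dihydro-1-benzofuran-6-ol | C=C(CO[Si](C)(C)C(C)(C)C)[C@H]1Oc2cc(O)c(Br)cc2C1 | intermediate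
8 | (2S)-5-bromo-2-{3-[(tert-butyldimethylsilyl)oxy]prop-1-en-2-yl}-2,3-dihydro-1-benzofuran-6-yl acetate | C=C(CO[Si](C)(C)C(C)(C)C)[C@H]1Oc2cc(OC(C)=O)c(Br)cc2C1 | intermediate
9 | (2S)-5-bromo-2-(3-hydroxyprop-1-en-2-yl)-2,3-dihydro-1-benzofuran-6-yl acetate | C=C(CO)[C@H]1Oc2cc(OC(C)=O)c(Br)cc2C1 | intermediate
10 | (2S)-5-bromo-2-(3-oxoprop-1-en-2-yl)-2,3-dihydro-1-benzofuran-6-yl acetate | C=C(C=O)[C@H]1Oc2cc(OC(C)=O)c(Br)cc2C1 | intermediate
11 | 2-[(2S)-6-acetoxy-5-bromo-2,3-dihydro-1-benzofuran-2-yl]prop-2-enoic acid | C=C(C(=O)O)[C@H]1Oc2cc(OC(C)=O)c(Br)cc2C1 | intermediate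
12 | 2-[(2S)-6-acetoxy-5-bromo-2,3-dihydro-1-benzofuran-2-yl]prop-2-enoyl hypoiodite | C=C(C(=O)OI)[C@H]1Oc2cc(OC(C)=O)c(Br)cc2C1 | intermediate
13 | (3aR,8bR)-6-acetoxy-7-bromo-3-methylidene-3a,8b-dihydro-2H-furo[3,2-b][1]benzofuran-2-one | C=C3[C@H]1Oc2cc(OC(C)=O)c(Br)cc2[C@H]1OC3=O | intermediate
14 | (2R,3R)-5-bromo-2-(3-hydroxyprop-1-en-2-yl)-2,3-dihydro-1-benzofuran-3,6-diol | C=C(CO)[C@H]1Oc2cc(O)c(Br)cc2[C@H]1O | intermediate
15 | (2R,3R)-5-(1-ethoxyethenyl)-2-(3-hydroxyprop-1-en-2-yl)-2,3-dihydro-1-benzofuran-3,6-diol | C=C(CO)[C@H]1Oc2cc(O)c(C(=C)OCC)cc2[C@H]1O | intermediate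
16 | 1-[(2R,3R)-3,6-dihydroxy-2-(3-hydroxyprop-1-en-2-yl)-2,3-dihydro-1-benzofuran-5-yl]ethan-1-one | C=C(CO)[C@H]1Oc2cc(O)c(C(C)=O)cc2[C@H]1O | intermediate
17 | 2-[(2R,3R)-5-acetyl-3,6-dihydroxy-2,3-dihydro-1-benzofuran-2-yl]prop-2-en-1-yl acetate | C=C(COC(C)=O)[C@H]1Oc2cc(O)c(C(C)=O)cc2[C@H]1O | intermediate
18 | angelic acid ((2Z)-2-methylbut-2-enoic acid) | C/C=C(/C)C(=O)O | starting material
19 | (2Z)-2-methylbut-2-enoic 2,4,6-trichlorobenzoic anhydride | C/C=C(/C)C(=O)OC(=O)c1c(Cl)cc(Cl)cc1Cl | intermediate
20 | (2R,3R)-5-acetyl-2-[3-(acetyloxy)prop-1-en-2-yl]-6-hydroxy-2,3-dihydro-1-benzofuran-3-yl (2Z)-2-methylbut-2-enoate | C=C(COC(C)=O)[C@H]1Oc2cc(O)c(C(C)=O)cc2[C@H]1OC(=O)/C(C)=C\C | target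

**Totals**
Total steps: 13. Longest linear sequence: 12 steps (from 3 through steps 2–13); the arene branch from 1 joins at step 4.

**Steps most likely to fail**

Step 9. Ionic iodination of the ring at C7 by acetyl hypoiodite may outrun the radical chain, and the C3 cation may lose the C2 proton and aromatise instead of being captured by the carboxylate. The fallback sets out from 11 and returns at 13. The benzylic position is first brominated under Wohl–Ziegler conditions (NBS, visible light, PhCF3, 0 °C) to give 2-[(2R)-6-acetoxy-3,5-dibromo-2,3-dihydro-1-benzofuran-2-yl]prop-2-enoic acid F1 as a mixture of C3 epimers. Ag2CO3 in MeCN at 0 °C then abstracts bromide so that the carboxylate closes the same cis-fused lactone 13 by intramolecular substitution. Oxygen is thus delivered in a separate ionic step instead of by hydrogen transfer.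

Step 4. Enantioselectivity may erode with this 2-(silyloxymethyl)diene, insertion may occur at the wrong diene terminus, or oxidative addition into the C–Br bond of the product may start a second annulation. The fallback sets out from 2 and 6 and returns at 7. A ligand-free Larock heteroannulation (Pd(OAc)2, NaHCO3, n-Bu4NCl, DMF, 60 °C) should give the racemic silyl ether F2, which is resolved by preparative chromatography on a chiral stationary phase. The (S)-enantiomer is 7 and the (R)-enantiomer F3 is set aside, so the configuration comes from resolution instead of from the catalyst.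

Step 13. The angeloyl group may isomerise to the E (tigloyl) isomer during activation, acylation of the hindered C3 hydroxyl may be slow enough for the phenol to compete, or the benzylic ester may ionise at 75 °C with loss of C3 configuration or elimination. The fallback sets out from 17 and returns at 20. The C3 hydroxyl is esterified at room temperature with 2-[bis(2,2,2-trifluoroethoxy)phosphoryl]propanoic acid (DCC, catalytic DMAP, CH2Cl2) to give the phosphonate ester F4. A Still–Gennari olefination with acetaldehyde (KN(SiMe3)2, 18-crown-6, THF, −78 °C, one extra equivalent of base for the phenol) then builds the Z-configured 2-methylbut-2-enoate on the substrate and gives 20.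

**Further compounds**
F1 | step 9 | 2-[(2R)-6-acetoxy-3,5-dibromo-2,3-dihydro-1-benzofuran-2-yl]prop-2-enoic acid (C3 epimer mixture) | C=C(C(=O)O)[C@H]1Oc2cc(OC(C)=O)c(Br)cc2C1Br
F2 | step 4 | racemic 5-bromo-2-{3-[(tert-butyldimethylsilyl)oxy]prop-1-en-2-yl}-2,3-dihydro-1-benzofuran-6-ol | C=C(CO[Si](C)(C)C(C)(C)C)C1Oc2cc(O)c(Br)cc2C1
F3 | step 4 | (2R)-5-bromo-2-{3-[(tert-butyldimethylsilyl)oxy]prop-1-en-2-yl}-2,3-dihydro-1-benzofuran-6-ol | C=C(CO[Si](C)(C)C(C)(C)C)[C@@H]1Oc2cc(O)c(Br)cc2C1
F4 | step 13 | 2-[(2R,3R)-5-acetyl-3-({2-[bis(2,2,2-trifluoroethoxy)phosphoryl]propanoyl}oxy)-6-hydroxy-2,3-dihydro-1-benzofuran-2-yl]prop-2-en-1-yl acetate (epimers at the phosphonate carbon) | C=C(COC(C)=O)[C@H]1Oc2cc(O)c(C(C)=O)cc2[C@H]1OC(=O)C(C)P(=O)(OCC(F)(F)F)OCC(F)(F)F
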